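## Structural features

Lepidine C is an achiral diaryl ether: two benzene rings joined through one oxygen, each carrying a (1H-imidazol-2-yl)methyl arm, so four aromatic rings are linked by one C–O–C bridge and two CH2 bridges. Ring A, numbered here with the methoxy carbon as C1, is 1,2,4-trisubstituted: the ether oxygen is on C4 (para to the methoxy group) and the imidazolylmethyl carbon on the adjacent C5. Ring B is a meta-disubstituted benzene with the ether oxygen and the imidazolylmethyl arm in a 1,3 relationship. There is no stereocenter and no ring fusion; the carbinol and chloride intermediates of the route are racemic and their centers are erased. The fragile elements are the two N–H imidazoles (nucleophilic, basic, metal-binding, so N1 must be masked through any aryne or organolithium step), the two doubly activated CH2 groups (acidic, oxidisable) and the electron-rich diaryl ether, which rules out dissolving-metal reductions. The real difficulty is the ortho O/C pair of ring A: a hindered diaryl ether bond must be made next to a carbon that carries an imidazole, with the right regiochemistry and without a long linear sequence. A second difficulty is that each benzylic carbon sits on C2 of an imidazole that is protonated in acid, so cation-based deoxygenation there is slow. The key step uses the C4(O)/C5(C) pair of ring A: it is the pattern left when an aryne takes up an oxygen nucleophile at one carbon and a carbon electrophile at the other, and a removable chlorine at C6 distinguishes the two aryne carbons.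

## Logic of the disconnections

**21 to 20.** Restored in the backward direction are the two N1–CH2Ph bonds, the aryl C6–Cl bond and the benzylic C–Cl bond. The N-benzyl groups are needed because free N–H imidazoles would be arylated by an aryne. The ring chlorine is the regiocontrol element of the key step, and the benzylic chloride is the handle for removing the ketone oxygen. The gain is that all four auxiliaries leave in one operation. The demand is a hydrogenolysis that cleaves four C–X bonds but leaves the diaryl ether C–O bonds and the C-benzyl C–C links intact.

**20 to 19 to 18.** The benzylic C–Cl bond is traced back to C–OH and then to C=O. The ring A methylene is taken back to a ketone because the key step delivers an acyl group at C5. Passing through the chloride avoids a benzylic cation beside a protonated imidazole. The demand is hydride delivery and chloride substitution at a carbon flanked by two ortho substituents.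

**18 to 7 plus 16 (made in the flask from 15, passing through 17).** The ring A bonds C4–O and C5–C(=O) are cut together. The reason is the vicinal O/C pattern. The gain is the largest in the route: 7 already holds ring B, its finished imidazolylmethyl arm, the second imidazole and the future benzylic carbon, so one step joins all fragments. The demands are regioselectivity (oxygen at C4, acyl at C5) and chemoselectivity of the intermediate aryl anion for acyl transfer.

**15 to 13 to 9 to 8.** The O–SO2CF3 bond, the C2–Si bond and the carbamate O–C bond are cut in turn. An ortho-silylaryl triflate is the aryne source that tolerates an ester. The carbamate is chosen because, with the chlorine, it directs metalation to the carbon between them. The demand is lithiation at low temperature without loss of LiCl from 11.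

**7 to 5 plus 6.** The ester C(acyl)–O bond is cut. This gives two small pieces of similar complexity. The acyl half is carried as 6, whose carbon leaving group departs irreversibly, so that no free imidazole-2-carboxylic acid, which would decarboxylate on warming, has to be handled. The demand is an acyl transfer mild enough that the activated ester 7 survives.

**6 to 1, and 5 to 4 to 3 plus 2.** Both imidazole C2–C bonds are cut: the C2–C(acyl) bond of 6 by direct C2-acylation of 1, and the C2–C(carbinol) bond of 4 by carbonyl addition of 3, which is made from 1. The benzylic C–O bond of 4 is restored on the way from 5. One starting material, 1, serves both halves, and 3 is needed once only. The demands are C2-selective functionalisation of 1 in both modes and a deoxygenation of 4 that does not rely on a stabilised cation.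

## Other disconnections considered

**Alternative 1:** The cut removes, on both rings at once, the aryl–C(=O) bond and the C(=O)–C2(imidazole) bond, so both benzylic carbons come from a one-carbon carbonyl source. Forward, diiodide A1 and two equivalents of stannane A2 would undergo a twofold carbonylative Stille coupling under Pd(PPh3)4 catalysis to give bis-ketone A3.

- In favour: the reaction class is established for aryl iodides and 2-stannyl azoles, both arms are treated identically, and no chlorine has to be carried and removed. On precedent for the key step it is the better plan.
- Against: the diaryl ether is not formed in the key step and must be built into A1 with two iodides already present. The iodide ortho to the aryloxy group is hindered and electron-rich, which favours direct coupling over carbonyl insertion. 2-Stannylimidazoles protodestannylate easily, and stoichiometric tin and a toxic gas under pressure are needed. A3 carries two ketones on imidazole C2, so the awkward deoxygenation is needed twice, once on ring B where no donor group helps.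
- Comparison: structurally, the chosen plan makes the hindered C–O bond and the C–C bond of ring A together; alternative 1 makes four C–C bonds but none of the ether. Mechanistically, alternative 1 uses known elementary steps while the chosen insertion is untested. In step count the two are about equal (A1 and A2 each need a few steps, then coupling, double reduction and deprotection).

**Alternative 2:** The cut runs through ring A: bonds C4–C5 and C2–C3 are broken. Pyrone A4 supplies C5, C6, C1 and C2 with the methoxy group and the ester carbon; aryl ynol ether A5 supplies C3 and C4 with the ring B oxygen attached. Forward, an inverse-demand [4+2] cycloaddition and retro-[4+2] extrusion of the lactone bridge would give diester A6.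

- In favour: regiochemistry follows from matched polarisation (the terminal carbon of A5 bonds to pyrone C6, the oxygen-bearing carbon to pyrone C3). No directing halogen and no aryl C–O coupling are needed, and the reaction class is known. On regiochemical certainty and precedent it is the better plan.
- Against: A5 is a sensitive ynol ether that takes several steps from a phenol, and A4 must also be made. A6 holds both benzylic carbons only as esters, so neither imidazole is attached; both arms still need acylation of 3 and a ketone deoxygenation beside an imidazole.
- Comparison: structurally, both plans create the C4/C5 pattern in one step, but the chosen plan also brings in ring B's finished arm and the second imidazole. Mechanistically, a predictable pericyclic sequence stands against an anionic chain with competing channels. In step economy the alternative is longer before and after its key step; the chosen plan is ahead if the insertion works.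

**Alternative 3:** The cut is at both CH2–C2(imidazole) bonds. Forward, the bis(N-acyloxyphthalimide) A7 would be reduced at a cathode to benzylic radicals, which NiCl2–2,2'-bipyridine catalysis couples with two equivalents of iodoimidazole A8 to give A9 at the methylene oxidation level.

- In favour: no ketone is formed, so the deoxygenation beside imidazole disappears and A9 is one deprotection from the target. After the key step this alternative is clearly better than the chosen plan. The reaction class (decarboxylative arylation of redox-active esters) is known, so it is also ahead on precedent.
- Against: the key step builds none of the diaryl ether, so A7 needs its own synthesis (ether formation, two acetic acid arms and their activation). Benzylic radicals dimerise readily and benzylic redox-active esters are labile. 2-Haloimidazoles are electron-rich, coordinating partners for nickel. Two couplings must succeed on one molecule.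
- Comparison: structurally, the chosen plan is more convergent because its key step makes the ether and one arm at once. Mechanistically, both rely on reactive intermediates (radicals or an aryl anion) that must be trapped faster than they are quenched; the alternative's trapping step has precedent, the chosen one does not. In step economy the alternative is shorter after the key step and longer before it, so the totals are comparable.

Key step: step 8

Remarks on the chemistry:

- Ring A numbering: C1 carries OMe, C4 the ether oxygen, C5 the benzylic carbon, C6 the temporary chlorine.
- The structures of 15, 7 and 18 were checked atom by atom against the regiochemistry expected for a 3-haloaryne; they are consistent and none needed correction.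
- Compounds 1, 2 and 8 and all reagents named are taken as commercial.
- Design changes for the key step: an ether solvent in place of a nitrile (no acidic C–H), a seed of pre-formed phenoxide, and slow addition of the aryne precursor.
- The acyl half of the ester is brought in as trichloromethyl ketone 6, made from 1 without an organometallic reagent, so the decarboxylation-prone free acid is avoided in the main line.

## Route

Step 1
Reactants: 1 1-benzylimidazole; 2 3-hydroxybenzaldehyde
Product: 4 racemic (1-benzylimidazol-2-yl)(3-hydroxyphenyl)methanol, via 1-benzyl-2-lithioimidazole 3 (not isolated)
Conditions: 1 (2.2 equiv), n-BuLi (2.1 equiv), THF, −78 °C; then 2 (1.0 equiv), −78 to 0 °C; aq NH4Cl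
Reagents that add atoms: none
Why: Kinetic C2-lithiation of an N-alkylimidazole and 1,2-addition to an aldehyde; one equivalent of 3 is spent deprotonating the phenol (returning 1), so no O-protection is needed, and the meta-phenoxide does not deactivate the aldehyde; the carbinol center forms racemic and is erased in step 2.

Step 2
Reactants: 4 racemic (1-benzylimidazol-2-yl)(3-hydroxyphenyl)methanol
Product: 5 3-[(1-benzylimidazol-2-yl)methyl]phenol
Conditions: I2 (0.5 equiv), 50% aq H3PO2 (5 equiv), AcOH, 100 °C; aq NaHCO3
Reagents that add atoms: none
Why: Reduction of a diaryl-type carbinol by HI generated in situ from iodine and hypophosphorous acid: iodide displaces the activated hydroxyl and the benzylic iodide beside the imidazolium is reduced by further iodide, a path that needs no free benzylic cation (which the protonated imidazole and the meta-hydroxyl could not stabilise); phenol and N-benzyl group are inert.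

Step 3
Reactants: 1 1-benzylimidazole
Product: 6 1-(1-benzylimidazol-2-yl)-2,2,2-trichloroethanone
Conditions: Cl3CCOCl (1.05 equiv), CH2Cl2, 0 °C to rt; then Et3N (1.1 equiv), 0 °C
Reagents that add atoms: trichloroacetyl chloride, O=C(Cl)C(Cl)(Cl)Cl
Why: Regel-type C2-acylation of an N-alkylimidazole by an acid chloride: acylation at N3 makes the C2–H acidic, and the derived ylide is acylated at carbon, so no organometallic reagent is needed; the trichloromethyl ketone is a storable acyl donor that stands in for the imidazole-2-carboxylic acid, which would decarboxylate on warming.

Step 4
Reactants: 5 3-[(1-benzylimidazol-2-yl)methyl]phenol; 6 1-(1-benzylimidazol-2-yl)-2,2,2-trichloroethanone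
Product: 7 3-[(1-benzylimidazol-2-yl)methyl]phenyl 1-benzylimidazole-2-carboxylate
Conditions: 6 (1.15 equiv), DBU (0.3 equiv), MeCN, 0 °C to rt; evaporate, crystallise
Reagents that add atoms: none
Why: Haloform-type acyl transfer from a trichloromethyl ketone to an oxygen nucleophile: the phenoxide adds to the doubly activated carbonyl, trichloromethanide leaves and is protonated by the next phenol to chloroform, so catalytic base carries a chain and the C–C cleavage makes the transfer irreversible; the aryl ester formed is the activated acyl donor that the key step requires, and it is isolated without aqueous base.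

Step 5
Reactants: 8 3-chloro-4-methoxyphenol
Product: 9 3-chloro-4-methoxyphenyl N-isopropylcarbamate
Conditions: i-PrNCO, Et3N (0.2 equiv), CH2Cl2, rt
Reagents that add atoms: isopropyl isocyanate, CC(C)N=C=O
Why: Base-catalysed addition of a phenol to an isocyanate; the N–H carbamate is both a strong metalation director and cleavable under mild base later.

Step 6
Reactants: 9 3-chloro-4-methoxyphenyl N-isopropylcarbamate
Product: 13 3-chloro-4-methoxy-2-(trimethylsilyl)phenyl N-isopropylcarbamate, via N-silyl carbamate 10 (not isolated), via C2-lithio N-silyl carbamate 11 (not isolated), via N-silyl C2-silyl carbamate 12 (not isolated)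
Conditions: TBSOTf, TMEDA, Et2O, 0 °C to rt; n-BuLi, TMEDA, −78 °C; TMSCl, −78 °C to rt; aq NaHSO4
Reagents that add atoms: chlorotrimethylsilane, C[Si](C)(C)Cl
Why: Directed ortho-metalation: the N-silylated carbamate and the chlorine together make the hydrogen between them the most acidic, so lithiation and silylation occur at C2; at −78 °C the ortho-chloro aryllithium should neither lose LiCl nor undergo anionic Fries rearrangement, and the acidic work-up removes the N-silyl group.

Step 7
Reactants: 13 3-chloro-4-methoxy-2-(trimethylsilyl)phenyl N-isopropylcarbamate
Product: 15 3-chloro-4-methoxy-2-(trimethylsilyl)phenyl trifluoromethanesulfonate, via 3-chloro-4-methoxy-2-(trimethylsilyl)phenol 14 (not isolated)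
Conditions: DBU, Et2NH, MeCN, 40 °C; then PhNTf2, rt
Reagents that add atoms: N-phenylbis(trifluoromethanesulfonimide), O=S(=O)(N(c1ccccc1)S(=O)(=O)C(F)(F)F)C(F)(F)F
Why: E1cB cleavage of the N–H carbamate by DBU releases the phenoxide and isopropyl isocyanate, which diethylamine traps as a urea; the phenoxide is triflated in the same pot by a mild sulfonyl donor that leaves the aryl–silicon bond intact.

Step 8
Reactants: 7 3-[(1-benzylimidazol-2-yl)methyl]phenyl 1-benzylimidazole-2-carboxylate; 15 3-chloro-4-methoxy-2-(trimethylsilyl)phenyl trifluoromethanesulfonate
Product: 18 (1-benzylimidazol-2-yl)[6-[3-[(1-benzylimidazol-2-yl)methyl]phenoxy]-2-chloro-3-methoxyphenyl]methanone, via 3-chloro-4-methoxybenzyne 16 (not isolated), via 2-aryloxy-6-chloroaryl potassium 17 (not isolated)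
Conditions: KF (3 equiv), 18-crown-6 (3 equiv), potassium phenoxide of 5 (0.1 equiv, from 5 and KH), THF, 0 °C to rt; 15 (1.3 equiv) added over 4 h
Reagents that add atoms: none
Why: Proposed new method: fluoride desilylates 15 and triflate leaves to give aryne 16; the potassium phenoxide of 5 (seeded, then released continuously) adds to aryne carbon C4, remote from chlorine, to give aryl anion 17 at C5, which attacks the activated ester carbonyl of a second molecule of 7 and collapses to ketone 18 while expelling the next phenoxide, so the net result is insertion of the aryne into the aryl O–C(acyl) bond by an anionic chain (any ester opened by fluoride re-enters as an acyl donor). The closest known reaction types are aryne sigma-insertion into N–C(O) bonds of amides and ureas and into C–Cl bonds of acid chlorides, and O-arylation of phenoxides by arynes; insertion into an aryl ester C–O bond is the new element. No ring is closed and no stereocenter is formed. Regioselectivity (oxygen at C4, acyl at C5) is needed: the inductively withdrawing chlorine at C6 distorts the aryne so that C4 is the more electrophilic carbon and the developing carbanion sits next to chlorine, and the methoxy group at C1, nearer to C5, weakly reinforces the same sense. The aryl anion must prefer acyl transfer to protonation: THF replaces acetonitrile, the ester is an activated aryl ester whose imidazole N3 can chelate the potassium ion, and 15 is added slowly so that 17 always meets an excess of 7. The phenoxide must outcompete the neutral imidazole N3 atoms and fluoride for the aryne: the crown-ether-separated phenoxide is the strongest nucleophile present and the seed keeps its concentration up from the start. A second addition to 18 should be held back because the new ketone is flanked by chlorine and the aryloxy group.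

Step 9
Reactants: 18 (1-benzylimidazol-2-yl)[6-[3-[(1-benzylimidazol-2-yl)methyl]phenoxy]-2-chloro-3-methoxyphenyl]methanone
Product: 19 racemic (1-benzylimidazol-2-yl)[6-[3-[(1-benzylimidazol-2-yl)methyl]phenoxy]-2-chloro-3-methoxyphenyl]methanol
Conditions: NaBH4, MeOH–THF, 0 °C
Reagents that add atoms: none
Why: Borohydride reduction of an aryl 2-imidazolyl ketone, activated by the azole and still open to a small hydride despite two ortho substituents; aryl chloride, ethers and N-benzyl groups are inert; the carbinol center forms racemic and is erased in step 11.

Step 10
Reactants: 19 racemic (1-benzylimidazol-2-yl)[6-[3-[(1-benzylimidazol-2-yl)methyl]phenoxy]-2-chloro-3-methoxyphenyl]methanol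
Product: 20 racemic 1-benzyl-2-[chloro[6-[3-[(1-benzylimidazol-2-yl)methyl]phenoxy]-2-chloro-3-methoxyphenyl]methyl]imidazole (handled as its bis-hydrochloride)
Conditions: SOCl2, CH2Cl2, 0 to 40 °C; evaporate
Reagents that add atoms: thionyl chloride, O=S(Cl)Cl
Why: Conversion of a benzylic alcohol into the chloride through its chlorosulfite with chloride as nucleophile; the HCl formed protonates both imidazoles, which protects the product from self-alkylation, and the chloride is a handle the next step removes without a benzylic cation.

Step 11
Reactants: 20 racemic 1-benzyl-2-[chloro[6-[3-[(1-benzylimidazol-2-yl)methyl]phenoxy]-2-chloro-3-methoxyphenyl]methyl]imidazole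
Product: 21 lepidine C
Conditions: H2 (5 atm), Pd(OH)2 on carbon, AcOH, rt then 60 °C; aq NH3
Reagents that add atoms: none
Why: Catalytic hydrogenolysis: the benzylic C–Cl bond should go first, then the aryl C–Cl bond, and the two N-benzyl groups follow in the acidic medium that keeps the imidazoles protonated and off the catalyst (N-benzylimidazoles are slow but established substrates); diaryl ether C–O bonds and the C-benzyl C–C links are not cleaved, and basic work-up gives the free base.

## Compound list

1 | 1-benzylimidazole | c1ccc(Cn2ccnc2)cc1 | starting material
2 | 3-hydroxybenzaldehyde | O=Cc1cccc(O)c1 | starting material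
3 | 1-benzyl-2-lithioimidazole | [Li]c1nccn1Cc1ccccc1 | intermediate
4 | racemic (1-benzylimidazol-2-yl)(3-hydroxyphenyl)methanol | OC(c1cccc(O)c1)c1nccn1Cc1ccccc1 | intermediate
5 | 3-[(1-benzylimidazol-2-yl)methyl]phenol | Oc1cccc(Cc2nccn2Cc2ccccc2)c1 | intermediate
6 | 1-(1-benzylimidazol-2-yl)-2,2,2-trichloroethanone | O=C(c1nccn1Cc1ccccc1)C(Cl)(Cl)Cl | intermediate
7 | 3-[(1-benzylimidazol-2-yl)methyl]phenyl 1-benzylimidazole-2-carboxylate | O=C(Oc1cccc(Cc2nccn2Cc2ccccc2)c1)c1nccn1Cc1ccccc1 | intermediate
8 | 3-chloro-4-methoxyphenol | COc1ccc(O)cc1Cl | starting material
9 | 3-chloro-4-methoxyphenyl N-isopropylcarbamate | COc1ccc(OC(=O)NC(C)C)cc1Cl | intermediate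
10 | 3-chloro-4-methoxyphenyl N-(tert-butyldimethylsilyl)-N-isopropylcarbamate | COc1ccc(OC(=O)N(C(C)C)[Si](C)(C)C(C)(C)C)cc1Cl | intermediate
11 | 3-chloro-2-lithio-4-methoxyphenyl N-(tert-butyldimethylsilyl)-N-isopropylcarbamate | COc1ccc(OC(=O)N(C(C)C)[Si](C)(C)C(C)(C)C)c([Li])c1Cl | intermediate
12 | 3-chloro-4-methoxy-2-(trimethylsilyl)phenyl N-(tert-butyldimethylsilyl)-N-isopropylcarbamate | COc1ccc(OC(=O)N(C(C)C)[Si](C)(C)C(C)(C)C)c([Si](C)(C)C)c1Cl | intermediate
13 | 3-chloro-4-methoxy-2-(trimethylsilyl)phenyl N-isopropylcarbamate | COc1ccc(OC(=O)NC(C)C)c([Si](C)(C)C)c1Cl | intermediate
14 | 3-chloro-4-methoxy-2-(trimethylsilyl)phenol | COc1ccc(O)c([Si](C)(C)C)c1Cl | intermediate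
15 | 3-chloro-4-methoxy-2-(trimethylsilyl)phenyl trifluoromethanesulfonate | COc1ccc(OS(=O)(=O)C(F)(F)F)c([Si](C)(C)C)c1Cl | intermediate
16 | 3-chloro-4-methoxybenzyne | COC1=C(Cl)C#CC=C1 | intermediate
17 | [6-[3-[(1-benzylimidazol-2-yl)methyl]phenoxy]-2-chloro-3-methoxyphenyl]potassium | COc1ccc(Oc2cccc(Cc3nccn3Cc3ccccc3)c2)c([K])c1Cl | intermediate
18 | (1-benzylimidazol-2-yl)[6-[3-[(1-benzylimidazol-2-yl)methyl]phenoxy]-2-chloro-3-methoxyphenyl]methanone | COc1ccc(Oc2cccc(Cc3nccn3Cc3ccccc3)c2)c(C(=O)c2nccn2Cc2ccccc2)c1Cl | intermediate
19 | racemic (1-benzylimidazol-2-yl)[6-[3-[(1-benzylimidazol-2-yl)methyl]phenoxy]-2-chloro-3-methoxyphenyl]methanol | COc1ccc(Oc2cccc(Cc3nccn3Cc3ccccc3)c2)c(C(O)c2nccn2Cc2ccccc2)c1Cl | intermediate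
20 | racemic 1-benzyl-2-[chloro[6-[3-[(1-benzylimidazol-2-yl)methyl]phenoxy]-2-chloro-3-methoxyphenyl]methyl]imidazole | COc1ccc(Oc2cccc(Cc3nccn3Cc3ccccc3)c2)c(C(Cl)c2nccn2Cc2ccccc2)c1Cl | intermediate
21 | lepidine C | COc1ccc(Oc2cccc(Cc3ncc[nH]3)c2)c(Cc2ncc[nH]2)c1 | target

## Step count and least certain steps

Total step count: 11 steps. Longest linear sequence: 7 steps, reached by two branches of equal length. One runs 1 to 4 to 5 to 7 to 18 to 19 to 20 to 21 (steps 1, 2, 4, 8, 9, 10 and 11). The other runs 8 to 9 to 13 to 15 to 18 to 19 to 20 to 21 (steps 5, 6, 7, 8, 9, 10 and 11). Ketone 6 (step 3) joins the first branch at step 4.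

The least certain steps are 8, 2, 4 and 10.

**Step 8 (key step, proposed new method).** Several processes could divert the chain:

- Protonation of aryl anion 17 before it is acylated (by traces of water or by the acidic CH2 between ring B and its imidazole) would give O-arylation without the C–C bond.
- Addition of the neutral imidazole N3 atoms to the aryne would compete with the phenoxide.
- Loss of chloride from the ortho-chloroaryl anion would generate a second aryne.
- Opening of the ester by fluoride faster than the aryne is formed would upset the balance of the chain.

The fallback uses known chemistry only; it sets out from 5 and rejoins the route at 19. Commercial 2-chloro-4-fluoroanisole would be lithiated between the two halogens with LiN(i-Pr)2 in THF at −78 °C and formylated with DMF to give 2-chloro-6-fluoro-3-methoxybenzaldehyde F1. Nucleophilic aromatic substitution of the aldehyde-activated fluoride by phenol 5 (K2CO3, DMF, 90 °C) should give 6-[3-[(1-benzylimidazol-2-yl)methyl]phenoxy]-2-chloro-3-methoxybenzaldehyde F2. Addition of organolithium 3 (THF, −78 °C) to F2 then gives carbinol 19, and steps 10 and 11 follow unchanged. This gives up the one-step convergence and makes 6, 7 and 15 unnecessary, but each operation is standard.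

**Step 2.** With no cation stabilisation available, exchange of the hydroxyl for iodide may be slow, so the reduction could stall at the carbinol or its acetate. The fallback avoids the carbinol altogether; it sets out from 1 and returns at 5. Organolithium 3 would be quenched with iodine to give 1-benzyl-2-iodoimidazole F3. Negishi coupling of F3 with commercial (3-methoxybenzyl)zinc chloride under Pd(PPh3)4 catalysis in THF at 50 °C should give 1-benzyl-2-(3-methoxybenzyl)imidazole F4. Demethylation with BBr3 in CH2Cl2 then gives 5.

**Step 4.** The tetrahedral adduct may return phenoxide much more often than it releases trichloromethanide, so the transfer to a phenol could be slow. Trichloromethanide may also lose chloride before it is protonated, and the resulting carbene would consume phenoxide. Hydrolysis of the activated ester 7 during isolation would erode the supply of the key precursor. The fallback replaces the ketone by the free acid and a carbodiimide coupling; it sets out from 1 and returns at 7. Organolithium 3, made from 1 as in step 1, would be carboxylated with CO2 (THF, −78 °C to rt) and the product isolated cold at pH 4 as 1-benzylimidazole-2-carboxylic acid F5. Steglich esterification of F5 with phenol 5 (EDC·HCl, DMAP, CH2Cl2–DMF, 0 °C to rt) then gives 7 without heating the acid.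

**Step 10.** Substitution at the doubly ortho-flanked, cation-destabilised carbinol carbon may be sluggish, and any free-base chloride could self-alkylate through imidazole N3. The fallback switches to a radical deoxygenation; it sets out from 19 and returns at 21. Carbinol 19 would be acylated with 1,1'-thiocarbonyldiimidazole (DMAP, 1,2-dichloroethane, 60 °C) to give O-[(1-benzylimidazol-2-yl)[6-[3-[(1-benzylimidazol-2-yl)methyl]phenoxy]-2-chloro-3-methoxyphenyl]methyl] imidazole-1-carbothioate F6. Barton–McCombie reduction of F6 (Bu3SnH, AIBN, toluene, 100 °C) should give 1-benzyl-2-[[6-[3-[(1-benzylimidazol-2-yl)methyl]phenoxy]-2-chloro-3-methoxyphenyl]methyl]imidazole F7. Hydrogenolysis of F7 under the conditions of step 11 then gives 21.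

## Further compounds

F1 | step 8 | 2-chloro-6-fluoro-3-methoxybenzaldehyde | COc1ccc(F)c(C=O)c1Cl
F2 | step 8 | 6-[3-[(1-benzylimidazol-2-yl)methyl]phenoxy]-2-chloro-3-methoxybenzaldehyde | COc1ccc(Oc2cccc(Cc3nccn3Cc3ccccc3)c2)c(C=O)c1Cl
F3 | step 2 | 1-benzyl-2-iodoimidazole | Ic1nccn1Cc1ccccc1
F4 | step 2 | 1-benzyl-2-(3-methoxybenzyl)imidazole | COc1cccc(Cc2nccn2Cc2ccccc2)c1
F5 | step 4 | 1-benzylimidazole-2-carboxylic acid | O=C(O)c1nccn1Cc1ccccc1
F6 | step 10 | O-[(1-benzylimidazol-2-yl)[6-[3-[(1-benzylimidazol-2-yl)methyl]phenoxy]-2-chloro-3-methoxyphenyl]methyl] imidazole-1-carbothioate | COc1ccc(Oc2cccc(Cc3nccn3Cc3ccccc3)c2)c(C(OC(=S)n2ccnc2)c2nccn2Cc2ccccc2)c1Cl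
F7 | step 10 | 1-benzyl-2-[[6-[3-[(1-benzylimidazol-2-yl)methyl]phenoxy]-2-chloro-3-methoxyphenyl]methyl]imidazole | COc1ccc(Oc2cccc(Cc3nccn3Cc3ccccc3)c2)c(Cc2nccn2Cc2ccccc2)c1Cl
A1 | alternative 1 | 2-iodo-1-(3-iodophenoxy)-4-methoxybenzene | COc1ccc(Oc2cccc(I)c2)c(I)c1
A2 | alternative 1 | 2-(tributylstannyl)-1-[2-(trimethylsilyl)ethoxymethyl]imidazole | CCCC[Sn](CCCC)(CCCC)c1nccn1COCC[Si](C)(C)C
A3 | alternative 1 | [2-[3-[1-[2-(trimethylsilyl)ethoxymethyl]imidazole-2-carbonyl]phenoxy]-5-methoxyphenyl][1-[2-(trimethylsilyl)ethoxymethyl]imidazol-2-yl]methanone | COc1ccc(Oc2cccc(C(=O)c3nccn3COCC[Si](C)(C)C)c2)c(C(=O)c2nccn2COCC[Si](C)(C)C)c1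
A4 | alternative 2 | methyl 5-methoxy-2-oxo-2H-pyran-3-carboxylate | COC(=O)C1=CC(OC)=COC1=O
A5 | alternative 2 | methyl 3-(ethynyloxy)benzoate | C#COc1cccc(C(=O)OC)c1
A6 | alternative 2 | methyl 5-methoxy-2-[3-(methoxycarbonyl)phenoxy]benzoate | COC(=O)c1cccc(Oc2ccc(OC)cc2C(=O)OC)c1
A7 | alternative 3 | bis(1,3-dioxoisoindolin-2-yl) ester of 2-[2-[3-(carboxymethyl)phenoxy]-5-methoxyphenyl]acetic acid | COc1ccc(Oc2cccc(CC(=O)ON3C(=O)c4ccccc4C3=O)c2)c(CC(=O)ON2C(=O)c3ccccc3C2=O)c1
A8 | alternative 3 | 2-iodo-1-[2-(trimethylsilyl)ethoxymethyl]imidazole | Ic1nccn1COCC[Si](C)(C)C
A9 | alternative 3 | N,N'-bis[2-(trimethylsilyl)ethoxymethyl] lepidine C | COc1ccc(Oc2cccc(Cc3nccn3COCC[Si](C)(C)C)c2)c(Cc2nccn2COCC[Si](C)(C)C)c1
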